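**Retrosynthetic overview**
1. The diaryl ketone is not made by joining two arenes. Ring B (C1 aroyl, C2 CHO, C3 OH, C4 H, C5 OH, C6 prenyl) is built onto the ketone-bearing carbon by a [4+2] that forms C1–C6 and C2–C3; the diene (C3–C6) comes from γ-prenylated methyl acetoacetate.
2. The dienophile is an aurone-type enal. The ortho OH of ring A and the C=O are tied up as a benzofuran-3(2H)-one whose C2 becomes C1 of ring B. Cleavage of the spiro C–O bond (retro-oxa-Michael) aromatises ring B and frees the ring A phenol, so no protecting group is needed.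
3. The enal comes from 7-bromo-5-chloro-4-methoxy-6-methylbenzofuran-3(2H)-one and glyoxal mono-acetal. The furanone comes from the aryloxyacetic acid by Friedel–Crafts closure at the one free position of ring A.
4. Br (ortho to OH) and Cl (para to OH) are placed on 3-methoxy-5-methylphenol before any C–C bond is made.
5. Ring order: furanone ring (step 4), then the spiro cyclohexene that becomes ring B (step 10); the furanone ring is opened and ring B aromatised in that same step.

Key step: step 10

Assumption: the target has no stereocentre and no stereogenic double bond, so no configuration has to be set. The E/Z mixtures of 12 and 13 and the diastereomer mixture of 14 converge in the aromatisation, and their SMILES are given without stereodescriptors.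

**Route**

Step 1
Reactants: 1 3-methoxy-5-methylphenol
Product: 2 2-bromo-5-methoxy-3-methylphenol
Conditions: NBS (1.0 equiv), iPr2NH (10 mol%), CH2Cl2, 0 °C
Reagents that add atoms: N-bromosuccinimide, O=C1CCC(=O)N1Br
Why: Amine-mediated ortho-selective electrophilic bromination of a phenol (SEAr) should take the ortho position that is also para to OMe, rather than the one flanked by two oxygens.

Step 2
Reactants: 2 2-bromo-5-methoxy-3-methylphenol
Product: 3 2-bromo-4-chloro-5-methoxy-3-methylphenol
Conditions: SO2Cl2 (1.05 equiv), CH2Cl2, 0 °C to rt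
Reagents that add atoms: sulfuryl chloride, O=S(=O)(Cl)Cl
Why: Electrophilic aromatic chlorination of the free phenol should go para to OH (also ortho to OMe), since the only other open site lies between the two oxygens and is the least reactive of an orcinol ether.

Step 3
Reactants: 3 2-bromo-4-chloro-5-methoxy-3-methylphenol
Product: 4 2-(2-bromo-4-chloro-5-methoxy-3-methylphenoxy)acetic acid
Conditions: ClCH2CO2H, aq. NaOH, reflux; then HCl
Reagents that add atoms: chloroacetic acid, OC(=O)CCl
Why: Williamson ether synthesis of the phenoxide with chloroacetate, the standard entry to aryloxyacetic acids of halogenated phenols.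

Step 4
Reactants: 4 2-(2-bromo-4-chloro-5-methoxy-3-methylphenoxy)acetic acid
Product: 5 7-bromo-5-chloro-4-methoxy-6-methylbenzofuran-3(2H)-one
Conditions: P2O5/MeSO3H (1:10 w/w), 50 °C
Reagents that add atoms: none
Why: Intramolecular Friedel–Crafts acylation can only close at the single free ring position, which is ortho to both ether oxygens and para to the methyl group, and non-Lewis-acidic conditions should spare the OMe next to the new carbonyl.

Step 5
Reactants: 5 7-bromo-5-chloro-4-methoxy-6-methylbenzofuran-3(2H)-one; 6 2,2-dimethoxyacetaldehyde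
Product: 7 (Z)-7-bromo-5-chloro-2-(2,2-dimethoxyethylidene)-4-methoxy-6-methylbenzofuran-3(2H)-one
Conditions: 6 (60% aq., 3 equiv), piperidine (20 mol%), AcOH (20 mol%), EtOH, rt
Reagents that add atoms: none
Why: Knoevenagel-type aldol condensation at the acidic C2–H2 of the benzofuranone (the aurone synthesis) should give the thermodynamically preferred Z alkylidene, and the excess aldehyde should suppress addition of a second furanone.

Step 6
Reactants: 7 (Z)-7-bromo-5-chloro-2-(2,2-dimethoxyethylidene)-4-methoxy-6-methylbenzofuran-3(2H)-one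
Product: 8 (Z)-2-(7-bromo-5-chloro-4-methoxy-6-methyl-3-oxobenzofuran-2(3H)-ylidene)acetaldehyde
Conditions: TFA/H2O (9:1), CH2Cl2, 0 °C; used crude
Reagents that add atoms: water, O
Why: Acid-catalysed acetal hydrolysis, helped by donation from the ring oxygen into the intermediate oxocarbenium ion, should unveil the enal without touching the aryl halides.

Step 7
Reactants: 9 methyl acetoacetate; 10 1-bromo-3-methylbut-2-ene (prenyl bromide)
Product: 11 methyl 7-methyl-3-oxooct-6-enoate
Conditions: LDA (2.1 equiv), THF, −78 to 0 °C; then 10, 0 °C; aq. HCl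
Reagents that add atoms: none
Why: After double deprotonation of the β-keto ester the γ-carbon is the most nucleophilic site, and its SN2 alkylation by the allylic bromide is the standard γ-alkylation of acetoacetates.

Step 8
Reactants: 11 methyl 7-methyl-3-oxooct-6-enoate
Product: 12 methyl 7-methyl-3-(trimethylsilyloxy)octa-2,6-dienoate
Conditions: TMSCl, Et3N, hexane/Et2O, rt
Reagents that add atoms: chlorotrimethylsilane, C[Si](C)(C)Cl
Why: O-Silylation of the enolisable β-keto ester gives the silyl enol ether, the usual first stage of 1,3-bis(silyloxy)diene preparation.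

Step 9
Reactants: 12 methyl 7-methyl-3-(trimethylsilyloxy)octa-2,6-dienoate
Product: 13 1-methoxy-7-methyl-1,3-bis(trimethylsilyloxy)octa-1,3,6-triene
Conditions: LDA, THF, −78 °C; then TMSCl, −78 to 0 °C; non-aqueous work-up
Reagents that add atoms: chlorotrimethylsilane, C[Si](C)(C)Cl
Why: γ-Deprotonation of the vinylogous ester and O-silylation of the resulting dienolate is the established route to 4-alkyl-1-methoxy-1,3-bis(silyloxy)butadienes.

Step 10
Reactants: 8 (Z)-2-(7-bromo-5-chloro-4-methoxy-6-methyl-3-oxobenzofuran-2(3H)-ylidene)acetaldehyde; 13 1-methoxy-7-methyl-1,3-bis(trimethylsilyloxy)octa-1,3,6-triene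
Product: 15 Pestalone G, via spiro cycloadduct 14 (not isolated)
Conditions: 13 (1.5 equiv), toluene, −20 °C to rt, no Lewis acid; then 1 M HCl, THF, 0 °C to rt
Reagents that add atoms: none
Why: Proposed new method: a thermal normal-demand Diels–Alder of the 1,3-bis(silyloxy)diene 13 with the exocyclic C=C of 8 should give spiro adduct 14, and mild acid should then hydrolyse the silyl ketal and silyl enol ether and trigger an E1cB retro-oxa-Michael cleavage of the spiro C–O bond (the H on C2 of the new ring is α to CHO, the leaving group is the ring A aryloxide) with loss of MeOH, so that ring B aromatises and the ring A phenol is released in one operation. The closest known reaction types are the spiro-annulating [4+2] reactions of aurones with siloxydienes, the eliminative aromatising [4+2] reactions of 1,3-bis(silyloxy)dienes with β-leaving-group enones and haloquinones, and the retro-oxa-Michael opening of chromanones and grisans to 2-hydroxyaryl ketones; their combination on a 2-alkylidenebenzofuranone has no precedent. Ring B is closed by an intermolecular [4+2] (bonds C1–C6 and C2–C3 of ring B; a stepwise Michael/Claisen course would give the same ring), and the four stereocentres of 14 are all erased by the aromatisation. The step needs one regiochemistry, prenyl-bearing diene terminus to benzofuranone C2: the aldehyde is the stronger acceptor, O1 on C2 makes the enal a vinylogous formate with its largest LUMO coefficient on C2, and the opposite orientation would have to join two fully substituted carbons (spiro C2 and C(OMe)(OSiMe3)). It also needs addition to C=C and not to the CHO group or to the enal as an oxadiene, which the absence of a Lewis acid should favour. Acid and not base is used for the aromatisation because base isomerises o-aroylbenzaldehydes of this kind to phthalides, and the acid is kept dilute so that the ortho-prenylphenol does not close to a chroman.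

**Compound list**
1 | 3-methoxy-5-methylphenol | COc1cc(C)cc(O)c1 | starting material
2 | 2-bromo-5-methoxy-3-methylphenol | COc1cc(O)c(Br)c(C)c1 | intermediate
3 | 2-bromo-4-chloro-5-methoxy-3-methylphenol | COc1cc(O)c(Br)c(C)c1Cl | intermediate
4 | 2-(2-bromo-4-chloro-5-methoxy-3-methylphenoxy)acetic acid | COc1cc(OCC(=O)O)c(Br)c(C)c1Cl | intermediate
5 | 7-bromo-5-chloro-4-methoxy-6-methylbenzofuran-3(2H)-one | COc1c(Cl)c(C)c(Br)c2OCC(=O)c12 | intermediate
6 | 2,2-dimethoxyacetaldehyde | COC(OC)C=O | starting material
7 | (Z)-7-bromo-5-chloro-2-(2,2-dimethoxyethylidene)-4-methoxy-6-methylbenzofuran-3(2H)-one | O=C1/C(=C/C(OC)OC)Oc2c(Br)c(C)c(Cl)c(OC)c12 | intermediate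
8 | (Z)-2-(7-bromo-5-chloro-4-methoxy-6-methyl-3-oxobenzofuran-2(3H)-ylidene)acetaldehyde | O=C1/C(=C/C=O)Oc2c(Br)c(C)c(Cl)c(OC)c12 | intermediate
9 | methyl acetoacetate | COC(=O)CC(C)=O | starting material
10 | 1-bromo-3-methylbut-2-ene (prenyl bromide) | CC(C)=CCBr | starting material
11 | methyl 7-methyl-3-oxooct-6-enoate | COC(=O)CC(=O)CCC=C(C)C | intermediate
12 | methyl 7-methyl-3-(trimethylsilyloxy)octa-2,6-dienoate (E/Z mixture) | COC(=O)C=C(CCC=C(C)C)O[Si](C)(C)C | intermediate
13 | 1-methoxy-7-methyl-1,3-bis(trimethylsilyloxy)octa-1,3,6-triene (geometric isomers) | COC(O[Si](C)(C)C)=CC(O[Si](C)(C)C)=CCC=C(C)C | intermediate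
14 | 7-bromo-5-chloro-3',4-dimethoxy-6-methyl-6'-(3-methylbut-2-en-1-yl)-3-oxo-3',5'-bis(trimethylsilyloxy)-3H-spiro[benzofuran-2,1'-cyclohexan]-4'-ene-2'-carbaldehyde (diastereomer mixture, not isolated) | COC1(O[Si](C)(C)C)C=C(O[Si](C)(C)C)C(CC=C(C)C)C2(Oc3c(Br)c(C)c(Cl)c(OC)c3C2=O)C1C=O | intermediate
15 | Pestalone G, 2-(3-bromo-5-chloro-2-hydroxy-6-methoxy-4-methylbenzoyl)-4,6-dihydroxy-3-(3-methylbut-2-en-1-yl)benzaldehyde | COc1c(Cl)c(C)c(Br)c(O)c1C(=O)c1c(C=O)c(O)cc(O)c1CC=C(C)C | target

**Step count**
Total: 10 steps. Longest linear sequence: 7 steps (steps 1–6 and 10); steps 7–9 make the diene.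

**Steps most likely to fail**

Step 10 (bears the label). What may go wrong: cycloaddition in the opposite orientation, steered by the ring ketone and the aromatic benzofuranolate it would generate; reaction of the enal as an oxadiene or at its C=O; or failure to form the spiro quaternary carbon. The fallback uses known chemistry, sets out from 3 and 13 and returns at 15. Mg-mediated ortho-formylation of phenol 3 (MgCl2, Et3N, paraformaldehyde, MeCN, reflux) at its one free position should give 3-bromo-5-chloro-2-hydroxy-6-methoxy-4-methylbenzaldehyde F1. Addition of lithiated methyl propiolate (3 equiv, THF, −78 °C) should give racemic methyl 4-(3-bromo-5-chloro-2-hydroxy-6-methoxy-4-methylphenyl)-4-hydroxybut-2-ynoate F2. This alkyne has the ester as its only acceptor, so the [4+2] with diene 13 (excess, toluene, 20–60 °C; then HCl, MeOH) can only place the prenyl-bearing terminus next to the carbinol carbon. After loss of MeOH, desilylation and lactonisation it should give racemic 3-(3-bromo-5-chloro-2-hydroxy-6-methoxy-4-methylphenyl)-5,7-dihydroxy-4-(3-methylbut-2-en-1-yl)isobenzofuran-1(3H)-one F3. The three phenols would then be protected (MOMCl, iPr2NEt) to give 3-[3-bromo-5-chloro-6-methoxy-2-(methoxymethoxy)-4-methylphenyl]-5,7-bis(methoxymethoxy)-4-(3-methylbut-2-en-1-yl)isobenzofuran-1(3H)-one F4. Reduction of the lactone (DIBAL-H, CH2Cl2, −78 to 0 °C) should give [3-bromo-5-chloro-6-methoxy-2-(methoxymethoxy)-4-methylphenyl][2-(hydroxymethyl)-3,5-bis(methoxymethoxy)-6-(3-methylbut-2-en-1-yl)phenyl]methanol F5. Swern oxidation of both benzylic alcohols at once should give 2-[3-bromo-5-chloro-6-methoxy-2-(methoxymethoxy)-4-methylbenzoyl]-4,6-bis(methoxymethoxy)-3-(3-methylbut-2-en-1-yl)benzaldehyde F6. Brief treatment with HCl in MeOH at rt should remove the MOM groups and give 15.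

Step 4. What may go wrong: slow acylation of a ring that carries two halogens, and acid-induced self-condensation of the furanone once formed. The fallback sets out from 3 and returns at 5, and reverses the order of bond formation (C–C first under chelation control, C–O ring closure second). Boron-directed ortho-acylation of phenol 3 with chloroacetonitrile (BCl3, AlCl3, CH2Cl2; then aq. HCl; Houben–Hoesch type, ortho to OH only) should give 2-chloro-1-(3-bromo-5-chloro-2-hydroxy-6-methoxy-4-methylphenyl)ethan-1-one F7. Intramolecular O-alkylation (NaOAc, EtOH, reflux) should then close the furanone ring to 5.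

Step 5. What may go wrong: Michael addition of a second furanone enolate to the alkylidene product, and base-induced decomposition of the electron-poor alkene. The fallback sets out from 5 and returns at 7, and separates C–C bond formation from dehydration. The lithium enolate of 5 (LiHMDS, THF, −78 °C) and anhydrous 6 should give the isolable aldol 7-bromo-5-chloro-2-(1-hydroxy-2,2-dimethoxyethyl)-4-methoxy-6-methylbenzofuran-3(2H)-one F8 (diastereomer mixture). Mesylation and elimination (MsCl, Et3N, CH2Cl2, 0 °C) should then give 7.

**Further compounds**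
F1 | step 10 | 3-bromo-5-chloro-2-hydroxy-6-methoxy-4-methylbenzaldehyde | COc1c(Cl)c(C)c(Br)c(O)c1C=O
F2 | step 10 | methyl 4-(3-bromo-5-chloro-2-hydroxy-6-methoxy-4-methylphenyl)-4-hydroxybut-2-ynoate (racemic) | COC(=O)C#CC(O)c1c(O)c(Br)c(C)c(Cl)c1OC
F3 | step 10 | 3-(3-bromo-5-chloro-2-hydroxy-6-methoxy-4-methylphenyl)-5,7-dihydroxy-4-(3-methylbut-2-en-1-yl)isobenzofuran-1(3H)-one (racemic) | COc1c(Cl)c(C)c(Br)c(O)c1C1OC(=O)c2c(O)cc(O)c(CC=C(C)C)c12
F4 | step 10 | 3-[3-bromo-5-chloro-6-methoxy-2-(methoxymethoxy)-4-methylphenyl]-5,7-bis(methoxymethoxy)-4-(3-methylbut-2-en-1-yl)isobenzofuran-1(3H)-one (racemic) | COCOc1cc(OCOC)c2C(=O)OC(c3c(OCOC)c(Br)c(C)c(Cl)c3OC)c2c1CC=C(C)C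
F5 | step 10 | [3-bromo-5-chloro-6-methoxy-2-(methoxymethoxy)-4-methylphenyl][2-(hydroxymethyl)-3,5-bis(methoxymethoxy)-6-(3-methylbut-2-en-1-yl)phenyl]methanol (racemic) | COCOc1cc(OCOC)c(CO)c(C(O)c2c(OCOC)c(Br)c(C)c(Cl)c2OC)c1CC=C(C)C
F6 | step 10 | 2-[3-bromo-5-chloro-6-methoxy-2-(methoxymethoxy)-4-methylbenzoyl]-4,6-bis(methoxymethoxy)-3-(3-methylbut-2-en-1-yl)benzaldehyde | COCOc1cc(OCOC)c(C=O)c(C(=O)c2c(OCOC)c(Br)c(C)c(Cl)c2OC)c1CC=C(C)C
F7 | step 4 | 2-chloro-1-(3-bromo-5-chloro-2-hydroxy-6-methoxy-4-methylphenyl)ethan-1-one | COc1c(Cl)c(C)c(Br)c(O)c1C(=O)CCl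
F8 | step 5 | 7-bromo-5-chloro-2-(1-hydroxy-2,2-dimethoxyethyl)-4-methoxy-6-methylbenzofuran-3(2H)-one (diastereomer mixture) | COc1c(Cl)c(C)c(Br)c2OC(C(O)C(OC)OC)C(=O)c12
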